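## Analysis of the target

The target 16 is a depside: two benzene rings joined by one aryl ester, with no further ring and no stereocentre, so the problem is one of substitution pattern and chemoselectivity only. Ring A is a 2-heptyl-4,6-dimethoxybenzoyl unit whose carbonyl carbon sits between a heptyl and a methoxy group. Ring B, numbered from the carbon that carries the ester oxygen (C1), bears methoxy at C3, the free carboxyl at C4 and pentyl at C5, three contiguous substituents with the carboxyl in the middle. The sensitive group is the central aryl ester, an acylated phenol that hydroxide or alkoxide would cleave, so the free acid cannot be released by saponification at the end. Both rings are also electron-rich enough to be halogenated or oxidised by unselective reagents. The difficulties are the crowded 3,4,5-pattern of ring B, the differentiation of its two oxygens (one methylated, one acylated), the esterification of a benzoic acid with two ortho substituents, and the unveiling of the carboxyl group beside a base-labile ester. The strategy rests on ring B C4: if it carries iodine, its C3 neighbour is already blocked by methoxy and the only free ortho position is C5–H. One palladium cycle can then place pentyl on C5 and a carbon substituent on C4, which is later cut down oxidatively to the carboxyl group.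

## Retrosynthetic reasoning

Target 16 to aldehyde 15. The carboxyl group on ring B C4 is traced to the formyl group of 15 (4-formyl-3-methoxy-5-pentylphenyl 2-heptyl-4,6-dimethoxybenzoate). No skeletal bond is cut; only the oxidation level changes. The gain is that the free acid appears in the last step from a neutral precursor under a buffered, weakly acidic Pinnick oxidation, so no carboxyl protecting group has to be removed next to the depside ester. The forward step must oxidise a formyl group with two ortho neighbours without chlorinating either ring.

Aldehyde 15 to cinnamate 13. The formyl carbon is traced to the aryl-bearing alkene carbon of 13, the (E)-acrylate ester on ring B C4. The C=C bond is cut and the two-carbon ester end is discarded. An alkene is chosen as the masked carboxyl because a Heck termination is the most dependable exit of the key step and needs no organometallic partner that could attack the depside ester. The forward reaction, a Lemieux–Johnson cleavage through diol 14, must cleave a conjugated, electron-poor and crowded alkene and leave both arenes alone.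

Cinnamate 13 to aryl iodide 10, 1-iodopentane 11 and methyl acrylate 12. Two bonds on adjacent carbons of ring B are cut together: C5–pentyl and C4–alkenyl. These are the two carbon substituents that make ring B crowded, and removing both at once reduces ring B to a simple para-iodinated phenol ether. The C3 methoxy group, which is needed in the target anyway, is the blocking ortho substituent that a Catellani reaction requires. Cutting only the C4–carbon bond would leave a tetrasubstituted aryl iodide that is no easier to make than the target ring. The forward reaction has to alkylate C5–H only, then vinylate C4, in that order, without direct Heck coupling of the unalkylated ring and without cleaving the aryl ester.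

Iodide 10 to acid 6 and phenol 8. The acyl C–O bond of the depside is cut. It is placed before the key step because phenol 8 is unhindered and robust, so the hindered acid 6 can be activated forcefully as its chloride 9. Esterification after the key step would mean carrying a protected phenol through the palladium chemistry and deprotecting beside the acrylate. The forward step must acylate a phenol with an acyl chloride shielded by two ortho substituents.

Phenol 8 to 3-methoxyphenol 7. The C–I bond is cut. The free hydroxyl of 7 is the stronger para director, so electrophilic iodination should go to the position para to it and ortho to methoxy, which is the position the key step needs.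

Acid 6 to aldehyde 5 and arene 3. The carboxyl carbon of ring A is removed at the oxidation level of an aldehyde. The position ortho to heptyl and para to a methoxy group is the natural site of electrophilic substitution in 3. A Vilsmeier–Haack formylation through iminium salt 4, followed by a Pinnick oxidation, therefore gives the acid without any directing group.

Arene 3 to bromide 1 and Grignard reagent 2. The aryl–heptyl bond is cut. Bromide 1 is symmetrical, so a Kumada coupling raises no regiochemical question and gives the ring A skeleton in one step from two commercial materials.

## Alternatives that were turned down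

Alternative 1: Ring B is cut into a four-carbon diene and a two-carbon dienophile. The bonds cut run from the carboxyl-bearing carbon to the methoxy-bearing carbon and from the pentyl-bearing carbon to its CH neighbour.
- Forward key step: 1,1-dimethoxy-3-(trimethylsilyloxy)buta-1,3-diene A1 and benzyl oct-2-ynoate A2 would be heated together. The methylene terminus of A1 attacks the beta-carbon of A2 and the ketene acetal carbon bonds to the alpha-carbon. Loss of one methoxy group and of the silyl group aromatises the adduct to benzyl 4-hydroxy-2-methoxy-6-pentylbenzoate A3, which would be acylated with 9 and hydrogenolysed.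
- For: one step sets all three substituents of ring B, with the two oxygens already differentiated and the carboxyl carbon at its final oxidation level. On these points it is stronger than the chosen route, which needs two oxidative steps after the key step.
- Against: a beta-alkyl alkynoate is a sluggish dienophile that needs prolonged heating, while A1 is a silyl ketene acetal prone to hydrolysis, silyl transfer and oligomerisation. Both A1 and A2 have to be prepared, so the step count comes out about equal.
- Comparison: the chosen route offers shelf-stable aromatic intermediates throughout, commercial building blocks, and a catalytic step whose regiochemistry is fixed by palladacycle geometry and not by the polarisation of a fragile diene.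

Alternative 2: Ring B is cut at the bond between the carboxyl-bearing and the pentyl-bearing carbons, and at the bond between the neighbouring oxygenated carbon and its CH.
- Forward key step: dibenzyl malonate A4 adds in Michael fashion to (E)-non-3-en-2-one A5 under an alkoxide base, and the adduct closes by intramolecular Claisen condensation to racemic benzyl trans-2-hydroxy-4-oxo-6-pentylcyclohex-2-ene-1-carboxylate A6. This would be dehydrogenated to benzyl 2,4-dihydroxy-6-pentylbenzoate A7, acylated at the para hydroxyl with 9, methylated at the hydrogen-bonded ortho hydroxyl and hydrogenolysed.
- For: the materials are the cheapest of all, the annulation is scalable, and chelation differentiates the two hydroxyls in the right sense. It is as strong as the chosen route on step count and stronger on cost.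
- Against: two stereocentres are made only to be destroyed. The aromatisation is the weak step, because halogenation and dehydrohalogenation of an enolised dione tend to halogenate the electron-rich resorcylate that forms. Methylating a hydrogen-bonded hydroxyl beside the depside ester also needs forcing basic conditions.
- Comparison: the chosen route changes no ring oxidation state, has the methoxy group in place from the first step, and puts its single risky operation in a catalytic C–C coupling and not in a redox aromatisation.

Alternative 3: Ring A is cut at its C1–C2 bond, between the carbon that carries the ester carbonyl and the heptyl-bearing carbon.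
- Forward key step: mild base would fold 4-(benzyloxycarbonyl)-3-methoxy-5-pentylphenyl 3,5,7-trioxotetradecanoate A8 by aldol attack of chain C2 on the C7 ketone and dehydration. The product is 4-(benzyloxycarbonyl)-3-methoxy-5-pentylphenyl 2-heptyl-4,6-dihydroxybenzoate A9, which still needs double O-methylation and hydrogenolysis.
- For: it mirrors polyketide logic and forms ring A with the depside ester already in place. It thereby avoids the hindered esterification, and on this point it is stronger than the chosen route.
- Against: A8 is an aryl ester of a beta-keto acid, an activated ester with a good phenoxide leaving group. Closure of the C5 enol oxygen onto C1, or Claisen closure of C6 onto C1, would each expel the ring B phenol and destroy the depside bond. Building A8 also needs polyanion acylations that an aryl ester does not tolerate, ring B must still be made separately, and one of the two new hydroxyls is chelated and hard to methylate.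
- Comparison: this is the longest and riskiest option, with the risk in a labile early intermediate. The chosen route keeps every intermediate a stable arene.

Key step: step 6

Assumption: the organopalladium species of step 6 stay bound to the catalyst and are not free compounds, so they carry no numbers; diol 14 is racemic and is drawn as one enantiomer.

## Route

Step 1
Reactants: 1 1-bromo-3,5-dimethoxybenzene; 2 heptylmagnesium bromide
Product: 3 1-heptyl-3,5-dimethoxybenzene
Conditions: NiCl2(dppp) (2 mol %; dppp = 1,3-bis(diphenylphosphino)propane), THF/Et2O, 0 °C to reflux
Reagents that add atoms: none
Why: Kumada–Corriu coupling: zerovalent nickel formed from NiCl2(dppp) and the Grignard reagent inserts into the C–Br bond of 1, and transmetalation and reductive elimination form the aryl–alkyl bond; the chelating diphosphine keeps the n-heptyl group from isomerising by beta-hydride elimination, and the aryl methyl ethers are inert.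

Step 2
Reactants: 3 1-heptyl-3,5-dimethoxybenzene
Product: 5 2-heptyl-4,6-dimethoxybenzaldehyde, via iminium chloride 4 (not isolated)
Conditions: POCl3, DMF, 0 °C to 60 °C; then H2O, 50 °C
Reagents that add atoms: N,N-dimethylformamide CN(C)C=O; water O
Why: Vilsmeier–Haack formylation: the chloroiminium ion from DMF and POCl3 attacks C2 of 3, which is ortho to one methoxy group and para to the other and less crowded than C4 between the two methoxy groups; water then hydrolyses iminium salt 4 to the aldehyde.

Step 3
Reactants: 5 2-heptyl-4,6-dimethoxybenzaldehyde
Product: 6 2-heptyl-4,6-dimethoxybenzoic acid
Conditions: NaClO2, NaH2PO4, 2-methyl-2-butene, t-BuOH/H2O, rt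
Reagents that add atoms: sodium chlorite [Na+].[O-]Cl=O
Why: Pinnick oxidation: chlorous acid adds to the formyl group and fragments to the acid and HOCl, which 2-methyl-2-butene traps before it can chlorinate the electron-rich ring; the two ortho substituents do not block this small oxidant.

Step 4
Reactants: 7 3-methoxyphenol
Product: 8 4-iodo-3-methoxyphenol
Conditions: N-iodosuccinimide (1.0 equiv), TsOH·H2O (10 mol %), MeCN, 0 °C to rt
Reagents that add atoms: N-iodosuccinimide O=C1CCC(=O)N1I
Why: Electrophilic aromatic iodination: acid-activated N-iodosuccinimide attacks the position para to the free hydroxyl, the stronger donor, which is the carbon next to the methoxy group; one equivalent at low temperature limits double iodination, and any 6-iodo isomer is removed by chromatography.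

Step 5
Reactants: 6 2-heptyl-4,6-dimethoxybenzoic acid; 8 4-iodo-3-methoxyphenol
Product: 10 4-iodo-3-methoxyphenyl 2-heptyl-4,6-dimethoxybenzoate, via acid chloride 9 (not isolated)
Conditions: (COCl)2, DMF (cat.), CH2Cl2, 0 °C to rt, evaporate; then 8, Et3N, DMAP (cat.), CH2Cl2, 0 °C to rt
Reagents that add atoms: none
Why: Acyl chloride formation under DMF catalysis, then DMAP-catalysed acylation of the unhindered phenol through the acylpyridinium ion, which overcomes the shielding of the carbonyl by the heptyl and methoxy groups; the aryl iodide is untouched.

Step 6
Reactants: 10 4-iodo-3-methoxyphenyl 2-heptyl-4,6-dimethoxybenzoate; 11 1-iodopentane; 12 methyl acrylate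
Product: 13 3-methoxy-4-[(E)-3-methoxy-3-oxoprop-1-enyl]-5-pentylphenyl 2-heptyl-4,6-dimethoxybenzoate
Conditions: Pd(OAc)2 (10 mol %), tri(2-furyl)phosphine (20 mol %), norbornene (3 equiv), Cs2CO3 (3 equiv), 11 (3 equiv), 12 (1.5 equiv), MeCN, 85 °C, sealed tube
Reagents that add atoms: none
Why: This is a Catellani reaction (palladium and norbornene cooperative catalysis) in its known three-component form, ortho C–H alkylation of an ortho-substituted aryl iodide by a primary alkyl iodide with ipso Heck termination by an acrylate. Zerovalent palladium, formed from Pd(OAc)2 and the phosphine, inserts into the C4–I bond of ring B, norbornene inserts syn and exo to give an alkylpalladium species without an accessible syn beta-hydrogen, and carbonate-assisted palladation of C5–H closes a five-membered aryl–norbornyl palladacycle of divalent palladium. 1-Iodopentane adds oxidatively to this electron-rich palladacycle to give tetravalent palladium, and reductive elimination forms the C5–pentyl bond at the aryl carbon. The aryl–norbornyl bond at C4 is now flanked by methoxy and pentyl, and this crowding drives beta-carbon elimination, which expels norbornene and returns divalent arylpalladium at C4. Syn insertion of methyl acrylate with the aryl group going to the unsubstituted carbon, followed by syn beta-hydride elimination, gives the cinnamate, and the base regenerates zerovalent palladium. No ring of the product is closed and no stereocentre is formed; the E geometry follows from beta-hydride elimination through the less crowded rotamer. Site selectivity is secured by the substrate, since C3 carries methoxy and only C5–H is within reach of the palladacycle, and order selectivity is secured because norbornene leaves only after both ortho positions are filled, with an excess of norbornene over the acrylate suppressing direct Heck coupling of the unalkylated arylpalladium. Chemoselectivity between the two iodides follows from their partners (the aryl iodide reacts with zerovalent palladium, the alkyl iodide with the palladacycle), and the depside ester, shielded by two ortho substituents, should survive anhydrous Cs2CO3 in MeCN.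

Step 7
Reactants: 13 3-methoxy-4-[(E)-3-methoxy-3-oxoprop-1-enyl]-5-pentylphenyl 2-heptyl-4,6-dimethoxybenzoate
Product: 15 4-formyl-3-methoxy-5-pentylphenyl 2-heptyl-4,6-dimethoxybenzoate, via syn diol 14 (not isolated)
Conditions: OsO4 (2 mol %), NaIO4 (4 equiv), 2,6-lutidine (2 equiv), 1,4-dioxane/H2O 3:1, rt
Reagents that add atoms: osmium tetroxide O=[Os](=O)(=O)=O (oxygen carrier); sodium periodate [Na+].[O-]I(=O)(=O)=O (terminal oxidant that restocks it)
Why: Lemieux–Johnson oxidation: OsO4 adds suprafacially to the (E)-alkene to give the racemic syn diol 14 after hydrolysis of the osmate ester, periodate cleaves the glycol and re-oxidises osmium, and 2,6-lutidine suppresses ketol by-products; the arenes and both esters are inert, and the two stereocentres of 14 are destroyed in the same flask.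

Step 8
Reactants: 15 4-formyl-3-methoxy-5-pentylphenyl 2-heptyl-4,6-dimethoxybenzoate
Product: 16 4-[(2-heptyl-4,6-dimethoxybenzoyl)oxy]-2-methoxy-6-pentylbenzoic acid
Conditions: NaClO2, NaH2PO4, 2-methyl-2-butene (excess), t-BuOH/THF/H2O, 0 °C to rt
Reagents that add atoms: sodium chlorite [Na+].[O-]Cl=O
Why: Pinnick oxidation under phosphate buffer: the weakly acidic medium leaves the depside ester intact, the small oxidant reaches the doubly ortho-substituted formyl group, and excess 2-methyl-2-butene removes HOCl before it can chlorinate either ring.

## Compound list

1 | 1-bromo-3,5-dimethoxybenzene | COc1cc(Br)cc(OC)c1 | starting material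
2 | heptylmagnesium bromide | CCCCCCC[Mg]Br | starting material
3 | 1-heptyl-3,5-dimethoxybenzene | CCCCCCCc1cc(OC)cc(OC)c1 | intermediate
4 | [(2-heptyl-4,6-dimethoxyphenyl)methylidene]dimethylammonium chloride | CCCCCCCc1cc(OC)cc(OC)c1C=[N+](C)C.[Cl-] | intermediate
5 | 2-heptyl-4,6-dimethoxybenzaldehyde | CCCCCCCc1cc(OC)cc(OC)c1C=O | intermediate
6 | 2-heptyl-4,6-dimethoxybenzoic acid | CCCCCCCc1cc(OC)cc(OC)c1C(=O)O | intermediate
7 | 3-methoxyphenol | COc1cccc(O)c1 | starting material
8 | 4-iodo-3-methoxyphenol | COc1cc(O)ccc1I | intermediate
9 | 2-heptyl-4,6-dimethoxybenzoyl chloride | CCCCCCCc1cc(OC)cc(OC)c1C(=O)Cl | intermediate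
10 | 4-iodo-3-methoxyphenyl 2-heptyl-4,6-dimethoxybenzoate | CCCCCCCc1cc(OC)cc(OC)c1C(=O)Oc1ccc(I)c(OC)c1 | intermediate
11 | 1-iodopentane | CCCCCI | starting material
12 | methyl acrylate | C=CC(=O)OC | starting material
13 | 3-methoxy-4-[(E)-3-methoxy-3-oxoprop-1-enyl]-5-pentylphenyl 2-heptyl-4,6-dimethoxybenzoate | CCCCCCCc1cc(OC)cc(OC)c1C(=O)Oc1cc(CCCCC)c(/C=C/C(=O)OC)c(OC)c1 | intermediate
14 | 4-[(1S*,2R*)-1,2-dihydroxy-3-methoxy-3-oxopropyl]-3-methoxy-5-pentylphenyl 2-heptyl-4,6-dimethoxybenzoate (racemic, (1S,2R) enantiomer drawn) | CCCCCCCc1cc(OC)cc(OC)c1C(=O)Oc1cc(CCCCC)c([C@H](O)[C@@H](O)C(=O)OC)c(OC)c1 | intermediate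
15 | 4-formyl-3-methoxy-5-pentylphenyl 2-heptyl-4,6-dimethoxybenzoate | CCCCCCCc1cc(OC)cc(OC)c1C(=O)Oc1cc(CCCCC)c(C=O)c(OC)c1 | intermediate
16 | 4-[(2-heptyl-4,6-dimethoxybenzoyl)oxy]-2-methoxy-6-pentylbenzoic acid | CCCCCCCc1cc(OC)cc(OC)c1C(=O)Oc1cc(CCCCC)c(C(=O)O)c(OC)c1 | target

## Step count and least certain steps

Total step count: 8. Longest linear sequence: 7 steps (steps 1, 2, 3, 5, 6, 7, 8, from 1 to 16); step 4 supplies the phenol arm.

Step 6 (key step). Several processes could go wrong:
- direct Heck coupling of the arylpalladium iodide with 12 before norbornene has inserted, which leaves C5–H unalkylated;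
- reductive elimination from the palladacycle that retains norbornene in the product;
- base-promoted cleavage of the depside ester followed by O-pentylation of the freed phenoxide;
- loss of 11 by elimination.

The fallback abandons C–H alkylation and builds ring B with its carbons already in place. It sets out from acid chloride 9 and comes back to the route at aldehyde 15. Commercial olivetol F1 is formylated (POCl3, DMF, then water) to 2,4-dihydroxy-6-pentylbenzaldehyde F2. The hydroxyl para to the formyl group, which is not hydrogen-bonded, is acylated selectively with 9 (Et3N, CH2Cl2, 0 °C) to 4-formyl-3-hydroxy-5-pentylphenyl 2-heptyl-4,6-dimethoxybenzoate F3. Methylation of the remaining chelated hydroxyl (MeI, K2CO3, acetone, reflux) gives 15, which continues with step 8.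

Step 4. Iodination may partly go ortho to the hydroxyl and para to the methoxy group, or twice, and the regioisomers may be hard to separate. The fallback uses a phenol whose halogen position is fixed by purchase. It sets out from acid chloride 9 and comes back at iodide 10. Commercial 4-bromo-3-methoxyphenol F4 is acylated with 9 (Et3N, DMAP, CH2Cl2) to 4-bromo-3-methoxyphenyl 2-heptyl-4,6-dimethoxybenzoate F5. A copper-catalysed aromatic halogen exchange (CuI, NaI, trans-N,N'-dimethylcyclohexane-1,2-diamine, 1,4-dioxane, 110 °C) then gives 10.

Step 7. Osmylation of the conjugated, electron-poor alkene, which is twisted out of the ring plane by two ortho groups, may be slow, and over-oxidation at the glycol stage may compete during long reaction times. The fallback replaces the osmium pathway by a cycloaddition-based cleavage. It sets out from 13 and comes back at 15. Ozonolysis (O3, CH2Cl2, −78 °C, stopped at the colour change of Sudan Red 7B so that the arenes are not attacked) gives the secondary ozonide methyl 5-{4-[(2-heptyl-4,6-dimethoxybenzoyl)oxy]-2-methoxy-6-pentylphenyl}-1,2,4-trioxolane-3-carboxylate F6, which dimethyl sulfide reduces to 15.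

Step 8. Electrophilic chlorination of one of the electron-rich rings by HOCl may outrun the scavenger, and the crowded formyl group may react slowly. The fallback changes the oxidant class to one that generates no electrophilic chlorine. It sets out from 15 and comes back at 16: KMnO4 in t-BuOH with aqueous NaH2PO4 buffer at 0 °C oxidises the aldehyde through a manganate ester within minutes, at a pH that the depside ester tolerates. This fallback makes no compound outside the compound list (F0).

## Further compounds

F1 | step 6 | olivetol (5-pentylbenzene-1,3-diol) | CCCCCc1cc(O)cc(O)c1
F2 | step 6 | 2,4-dihydroxy-6-pentylbenzaldehyde | CCCCCc1cc(O)cc(O)c1C=O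
F3 | step 6 | 4-formyl-3-hydroxy-5-pentylphenyl 2-heptyl-4,6-dimethoxybenzoate | CCCCCCCc1cc(OC)cc(OC)c1C(=O)Oc1cc(CCCCC)c(C=O)c(O)c1
F4 | step 4 | 4-bromo-3-methoxyphenol | COc1cc(O)ccc1Br
F5 | step 4 | 4-bromo-3-methoxyphenyl 2-heptyl-4,6-dimethoxybenzoate | CCCCCCCc1cc(OC)cc(OC)c1C(=O)Oc1ccc(Br)c(OC)c1
F6 | step 7 | methyl 5-{4-[(2-heptyl-4,6-dimethoxybenzoyl)oxy]-2-methoxy-6-pentylphenyl}-1,2,4-trioxolane-3-carboxylate (mixture of diastereomers) | CCCCCCCc1cc(OC)cc(OC)c1C(=O)Oc1cc(CCCCC)c(C2OOC(O2)C(=O)OC)c(OC)c1
F0 | step 8 | none | none
A1 | alternative 1 | 1,1-dimethoxy-3-(trimethylsilyloxy)buta-1,3-diene | C=C(O[Si](C)(C)C)C=C(OC)OC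
A2 | alternative 1 | benzyl oct-2-ynoate | CCCCCC#CC(=O)OCc1ccccc1
A3 | alternative 1 | benzyl 4-hydroxy-2-methoxy-6-pentylbenzoate | CCCCCc1cc(O)cc(OC)c1C(=O)OCc1ccccc1
A4 | alternative 2 | dibenzyl malonate | O=C(CC(=O)OCc1ccccc1)OCc1ccccc1
A5 | alternative 2 | (E)-non-3-en-2-one | CCCCC/C=C/C(C)=O
A6 | alternative 2 | benzyl trans-2-hydroxy-4-oxo-6-pentylcyclohex-2-ene-1-carboxylate (racemic) | CCCCC[C@@H]1CC(=O)C=C(O)[C@H]1C(=O)OCc1ccccc1
A7 | alternative 2 | benzyl 2,4-dihydroxy-6-pentylbenzoate | CCCCCc1cc(O)cc(O)c1C(=O)OCc1ccccc1
A8 | alternative 3 | 4-(benzyloxycarbonyl)-3-methoxy-5-pentylphenyl 3,5,7-trioxotetradecanoate | CCCCCCCC(=O)CC(=O)CC(=O)CC(=O)Oc1cc(CCCCC)c(C(=O)OCc2ccccc2)c(OC)c1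
A9 | alternative 3 | 4-(benzyloxycarbonyl)-3-methoxy-5-pentylphenyl 2-heptyl-4,6-dihydroxybenzoate | CCCCCCCc1cc(O)cc(O)c1C(=O)Oc1cc(CCCCC)c(C(=O)OCc2ccccc2)c(OC)c1
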